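## Retrosynthetic overview

1. The target is traced back to a C6 cyclohexanone: both exocyclic methylenes are unmasked last (Mannich, then Hofmann-type elimination), the C9 angelate and C6 acetate come from acylations, the γ-lactone from acid lactonisation, the C6 alcohol from a C8-hydroxyl-directed reduction and the C5 side chain from enolate alkylation.
2. That cyclohexanone comes from retro-aldol opening of a bicyclo[3.2.1]octane in which a temporary two-carbon bridge C1–C2 ties C10 to C6; the bridge is not discarded but becomes the C10 vinyl group.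
3. The bicycle comes from a (4+3) cycloaddition that forms C6–C7 and C9–C10 together: a chiral 1-alkoxy-2-siloxyallyl cation (C7–C8–C9 with O8 and O9) adds to a 1,3-bis(silyloxy)-4-methylcyclopentadiene (C10, C1, C2, C6, C5).
4. Enabling feature: C7–C8(O)–C9 is a 2-oxyallyl unit whose termini are bonded to C6 and C10. These two carbons are both bonded to C5 and carry on the same (α) face the C6 hydrogen and the C10 vinyl carbon C1, so C10–C1–C2–C6 closes a five-membered ring through C5, with the C6 oxygen and C1 placed 1,3 as in a cyclopentane-1,3-dione.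
5. Ring order: cyclopentadiene (from cyclopentane-1,3-dione), then the six-membered carbocycle inside the bicyclo[3.2.1]octene (key step), then opening of the five-membered ring, then the γ-lactone late.

Key step: step 5

Notation: the Why lines use elemanolide numbering (C1=C2 vinyl and C14 methyl on C10; C5 carries C4 with C15 and C3; C6 OAc; C7; C8 lactone O; C9 OAng; C11–C13 lactone); β is the face of the C10 methyl group, α that of the C10 vinyl group. Systematic names in the compound list use their own locants.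

Assumption: the (S)-1-phenylethyl group is taken to steer the diene to the face of the cation that gives the C9 configuration shown; if the sense of induction is the opposite, (R)-1-phenylethanol is used and nothing else changes.

## Route

Step 1
Reactants: 1 cyclopentane-1,3-dione
Product: 2 3-[(tert-butyldimethylsilyl)oxy]cyclopent-2-en-1-one
Conditions: TBSCl, Et3N, CH2Cl2, 0 °C to rt
Reagents that add atoms: tert-butyldimethylsilyl chloride, CC(C)(C)[Si](C)(C)Cl
Why: O-silylation of the enol form of the cyclic 1,3-diketone gives the vinylogous silyl ester; no stereocenter is formed.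

Step 2
Reactants: 2 3-[(tert-butyldimethylsilyl)oxy]cyclopent-2-en-1-one
Product: 3 (±)-3-[(tert-butyldimethylsilyl)oxy]-5-methylcyclopent-2-en-1-one
Conditions: LiN(iPr)2, THF, −78 °C; MeI, −78 to −20 °C
Reagents that add atoms: iodomethane, CI
Why: kinetic α′-deprotonation and methylation of the vinylogous ester (Stork–Danheiser alkylation); the new stereocenter is racemic and becomes sp2 in step 5.

Step 3
Reactants: 4 1,1-dimethoxypropan-2-one; 5 (S)-1-phenylethanol
Product: 6 1-methoxy-1-[(1S)-1-phenylethoxy]propan-2-one (both acetal epimers)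
Conditions: TsOH·H2O (1 mol %), cyclohexane, 70 °C, MeOH removed by distillation
Reagents that add atoms: none
Why: acid-catalysed transacetalisation, driven by removal of methanol, puts the chiral alkoxy group on the acetal carbon, whose configuration is irrelevant because it becomes a planar cation in step 5.

Step 4
Reactants: 6 1-methoxy-1-[(1S)-1-phenylethoxy]propan-2-one
Product: 7 triethyl({3-methoxy-3-[(1S)-1-phenylethoxy]prop-1-en-2-yl}oxy)silane
Conditions: LiN(iPr)2, THF, −78 °C; Et3SiCl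
Reagents that add atoms: chlorotriethylsilane, CC[Si](Cl)(CC)CC
Why: kinetic enolisation at the methyl group and O-silylation (silyl enol ether formation); no stereocenter is set.

Step 5
Reactants: 3 (±)-3-[(tert-butyldimethylsilyl)oxy]-5-methylcyclopent-2-en-1-one; 7 triethyl({3-methoxy-3-[(1S)-1-phenylethoxy]prop-1-en-2-yl}oxy)silane
Product: 9 1,6-bis[(tert-butyldimethylsilyl)oxy]-5-methyl-4-[(1S)-1-phenylethoxy]bicyclo[3.2.1]oct-6-en-3-one (4-alkoxy group equatorial), via bis(silyloxy)cyclopentadiene 8 (not isolated)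
Conditions: (a) 3, LiN(iPr)2, THF, −78 °C; TBSOTf; exchange to pentane, filtration; (b) 7, Me3SiOTf (10 mol %), CH2Cl2, −78 °C
Reagents that add atoms: tert-butyldimethylsilyl trifluoromethanesulfonate, CC(C)(C)[Si](C)(C)OS(=O)(=O)C(F)(F)F
Why: Me3SiOTf ionises the mixed acetal of 7 at the methoxy group to a 1-alkoxy-2-siloxyallyl (vinyl oxocarbenium) cation, which adds across the termini of diene 8 in the Mukaiyama sense: C10, the most nucleophilic terminus of the 1,3-dioxygenated diene, attacks the oxocarbenium carbon C9, and the remaining C7 enol silane then closes onto the oxygen-stabilised C6 cation (Mukaiyama–Michael) with release of the silyl group from O8. The closest known reaction type is the (4+3) cycloaddition of alkoxy-substituted siloxyallyl cations with furans and cyclopentadienes. The second bond closes the six-membered carbocycle C5–C10 in a 6-exo sense and the seven-membered ring C6–C7–C8–C9–C10–C1–C2 in a 7-endo sense, which together is the (4+3) mode enforced by the s-cis diene locked in the five-membered ring. C9 is set by the (S)-1-phenylethyl group, which shields one face of the cation, and its ether should end up equatorial (α, on the side of the new C1=C2 bridge) through the compact transition state; this is also the thermodynamic epimer next to the ketone, while C10 and C6 are fixed relative to C9 because both bonds form on the same face of the planar diene. The step needs regioselectivity (alkoxy-bearing carbon to the methyl-bearing terminus), secured by the matched polarity of C9 with C10 and of C7 with C6, and (4+3) rather than (3+2) or open-chain addition, secured by the cyclic s-cis diene and by the C6 oxygen that stabilises the intermediate cation until the ring closes.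

Step 6
Reactants: 9 1,6-bis[(tert-butyldimethylsilyl)oxy]-5-methyl-4-[(1S)-1-phenylethoxy]bicyclo[3.2.1]oct-6-en-3-one
Product: 11 tert-butyl {1,6-bis[(tert-butyldimethylsilyl)oxy]-5-methyl-3-oxo-4-[(1S)-1-phenylethoxy]bicyclo[3.2.1]oct-6-en-2-yl}acetate (side chain equatorial), via axial C7 epimer 10 (not isolated)
Conditions: LiN(iPr)2, THF, −78 °C; BrCH2CO2tBu, −78 to −40 °C; then DBU (cat.), THF, rt
Reagents that add atoms: tert-butyl bromoacetate, CC(C)(C)OC(=O)CBr
Why: enolate alkylation at C7, the only methylene next to the C8 ketone, occurs from the exo (β) face, and base then equilibrates the product to the thermodynamically preferred equatorial (α) side chain, cis to the C9 ether.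

Step 7
Reactants: 11 tert-butyl {1,6-bis[(tert-butyldimethylsilyl)oxy]-5-methyl-3-oxo-4-[(1S)-1-phenylethoxy]bicyclo[3.2.1]oct-6-en-2-yl}acetate
Product: 12 tert-butyl {1,6-bis[(tert-butyldimethylsilyl)oxy]-3-hydroxy-5-methyl-4-[(1S)-1-phenylethoxy]bicyclo[3.2.1]oct-6-en-2-yl}acetate (3-OH axial)
Conditions: LiBH(sBu)3, THF, −78 °C; then H2O
Reagents that add atoms: none
Why: substrate-controlled ketone reduction in which the bulky hydride attacks C8 from the exo (β) face, away from the two-carbon bridge, so the C8 hydroxyl is axial (α) and cis to the C7 and C9 substituents.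

Step 8
Reactants: 12 tert-butyl {1,6-bis[(tert-butyldimethylsilyl)oxy]-3-hydroxy-5-methyl-4-[(1S)-1-phenylethoxy]bicyclo[3.2.1]oct-6-en-2-yl}acetate
Product: 13 tert-butyl 2-{1,6-bis[(tert-butyldimethylsilyl)oxy]-3-hydroxy-5-methyl-4-[(1S)-1-phenylethoxy]bicyclo[3.2.1]oct-6-en-2-yl}-3-(dimethylamino)propanoate (both C11 epimers)
Conditions: LiN(iPr)2 (2.3 equiv), THF, −78 °C; CH2=NMe2+ I−, −78 to 0 °C
Reagents that add atoms: N,N-dimethylmethyleneiminium iodide (Eschenmoser's salt), C=[N+](C)C.[I-]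
Why: Mannich aminomethylation of the ester enolate (the C8 alkoxide is a spectator) installs the masked C13 methylene; the C11 configuration is irrelevant because C11 becomes sp2 in step 22.

Step 9
Reactants: 13 tert-butyl 2-{1,6-bis[(tert-butyldimethylsilyl)oxy]-3-hydroxy-5-methyl-4-[(1S)-1-phenylethoxy]bicyclo[3.2.1]oct-6-en-2-yl}-3-(dimethylamino)propanoate
Product: 14 tert-butyl 3-(dimethylamino)-2-{1,3-dihydroxy-5-methyl-6-oxo-4-[(1S)-1-phenylethoxy]bicyclo[3.2.1]octan-2-yl}propanoate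
Conditions: 48% aq. HF, MeCN, 0 °C to rt
Reagents that add atoms: none
Why: protodesilylation turns the silyl enol ether into the bridge ketone and the bridgehead silyl ether into the tertiary C6 alcohol, while the acidic medium keeps the β-hydroxy ketone from opening; no stereocenter changes.

Step 10
Reactants: 14 tert-butyl 3-(dimethylamino)-2-{1,3-dihydroxy-5-methyl-6-oxo-4-[(1S)-1-phenylethoxy]bicyclo[3.2.1]octan-2-yl}propanoate
Product: 15 tert-butyl 3-(dimethylamino)-2-{1-hydroxy-5-methyl-6-oxo-4-[(1S)-1-phenylethoxy]-3-[(triethylsilyl)oxy]bicyclo[3.2.1]octan-2-yl}propanoate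
Conditions: Et3SiCl, imidazole, CH2Cl2, −20 °C
Reagents that add atoms: chlorotriethylsilane, CC[Si](Cl)(CC)CC
Why: silyl ether formation with steric differentiation, in which the secondary C8 hydroxyl reacts and the tertiary bridgehead C6 hydroxyl does not.

Step 11
Reactants: 15 tert-butyl 3-(dimethylamino)-2-{1-hydroxy-5-methyl-6-oxo-4-[(1S)-1-phenylethoxy]-3-[(triethylsilyl)oxy]bicyclo[3.2.1]octan-2-yl}propanoate
Product: 17 tert-butyl 3-(dimethylamino)-2-{4-methyl-6-oxo-3-[(1S)-1-phenylethoxy]-2-[(triethylsilyl)oxy]-4-[1-(trifluoromethanesulfonyloxy)ethenyl]cyclohexyl}propanoate, via potassium enolate 16 (not isolated)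
Conditions: KN(SiMe3)2 (1.05 equiv), PhNTf2, THF, −78 to −40 °C
Reagents that add atoms: N-phenylbis(trifluoromethanesulfonimide), O=S(=O)(N(c1ccccc1)S(=O)(=O)C(F)(F)F)C(F)(F)F
Why: alkoxide-triggered retro-aldol fragmentation of the strained bicyclic β-hydroxy ketone cleaves the C2–C6 bond and gives the C6 ketone plus, regiospecifically, the methyl ketone enolate, which is trapped by O-triflation; no stereocenter is touched.

Step 12
Reactants: 17 tert-butyl 3-(dimethylamino)-2-{4-methyl-6-oxo-3-[(1S)-1-phenylethoxy]-2-[(triethylsilyl)oxy]-4-[1-(trifluoromethanesulfonyloxy)ethenyl]cyclohexyl}propanoate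
Product: 18 tert-butyl 3-(dimethylamino)-2-{4-ethenyl-4-methyl-6-oxo-3-[(1S)-1-phenylethoxy]-2-[(triethylsilyl)oxy]cyclohexyl}propanoate
Conditions: Pd(OAc)2 (5 mol %), PPh3, HCO2H, Et3N, DMF, 60 °C
Reagents that add atoms: none
Why: palladium-catalysed formate reduction of the enol triflate (hydride transfer to the vinylpalladium intermediate) gives the C10 vinyl group.

Step 13
Reactants: 18 tert-butyl 3-(dimethylamino)-2-{4-ethenyl-4-methyl-6-oxo-3-[(1S)-1-phenylethoxy]-2-[(triethylsilyl)oxy]cyclohexyl}propanoate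
Product: 19 tert-butyl 3-(dimethylamino)-2-{4-ethenyl-4-methyl-6-oxo-5-[2-oxo-2-(prop-2-en-1-yloxy)ethyl]-3-[(1S)-1-phenylethoxy]-2-[(triethylsilyl)oxy]cyclohexyl}propanoate
Conditions: LiN(iPr)2 (1.05 equiv), THF, −78 °C; BrCH2CO2CH2CH=CH2, DMPU, −78 to −40 °C
Reagents that add atoms: prop-2-en-1-yl bromoacetate, C=CCOC(=O)CBr
Why: kinetic enolate alkylation at the C5 methylene, in which the electrophile adds to the β face because the substituents at C7, C8 and C9 and the C10 vinyl group all shield the α face; this sets C5.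

Step 14
Reactants: 19 tert-butyl 3-(dimethylamino)-2-{4-ethenyl-4-methyl-6-oxo-5-[2-oxo-2-(prop-2-en-1-yloxy)ethyl]-3-[(1S)-1-phenylethoxy]-2-[(triethylsilyl)oxy]cyclohexyl}propanoate
Product: 21 tert-butyl 3-(dimethylamino)-2-{4-ethenyl-2,6-dihydroxy-4-methyl-5-[2-oxo-2-(prop-2-en-1-yloxy)ethyl]-3-[(1S)-1-phenylethoxy]cyclohexyl}propanoate, via beta-hydroxy ketone 20 (not isolated)
Conditions: AcOH/THF/H2O (3:1:1), rt; then Me4NBH(OAc)3, MeCN/AcOH, −30 °C
Reagents that add atoms: none
Why: after acidic removal of the silyl ether, the hydroxyl-directed Evans–Saksena reduction delivers hydride from the boron bound to the C8 α-oxygen to the α face of C6 and gives the 1,3-anti diol, that is the C6 β-alcohol.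

Step 15
Reactants: 21 tert-butyl 3-(dimethylamino)-2-{4-ethenyl-2,6-dihydroxy-4-methyl-5-[2-oxo-2-(prop-2-en-1-yloxy)ethyl]-3-[(1S)-1-phenylethoxy]cyclohexyl}propanoate
Product: 22 tert-butyl 2-{6-(acetyloxy)-4-ethenyl-2-hydroxy-4-methyl-5-[2-oxo-2-(prop-2-en-1-yloxy)ethyl]-3-[(1S)-1-phenylethoxy]cyclohexyl}-3-(dimethylamino)propanoate
Conditions: Ac2O, pyridine, DMAP (cat.), CH2Cl2, −20 °C
Reagents that add atoms: acetic anhydride, CC(=O)OC(C)=O
Why: selective acylation of the less hindered equatorial C6 hydroxyl over the axial C8 hydroxyl, which is flanked by the C7 and C9 substituents.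

Step 16
Reactants: 22 tert-butyl 2-{6-(acetyloxy)-4-ethenyl-2-hydroxy-4-methyl-5-[2-oxo-2-(prop-2-en-1-yloxy)ethyl]-3-[(1S)-1-phenylethoxy]cyclohexyl}-3-(dimethylamino)propanoate
Product: 23 prop-2-en-1-yl {4-(acetyloxy)-3-[(dimethylamino)methyl]-6-ethenyl-7-hydroxy-6-methyl-2-oxooctahydro-1-benzofuran-5-yl}acetate
Conditions: CF3CO2H/CH2Cl2/H2O (10:10:1), 0 °C to rt
Reagents that add atoms: none
Why: acidolysis of the tert-butyl ester and of the 1-phenylethyl ether (both through stabilised carbocations) is followed by spontaneous γ-lactonisation of the C12 acid onto the cis C8 hydroxyl, while the allyl ester and the acetate are stable to the acid.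

Step 17
Reactants: 23 prop-2-en-1-yl {4-(acetyloxy)-3-[(dimethylamino)methyl]-6-ethenyl-7-hydroxy-6-methyl-2-oxooctahydro-1-benzofuran-5-yl}acetate
Product: 24 4-(acetyloxy)-3-[(dimethylamino)methyl]-6-ethenyl-6-methyl-2-oxo-5-[2-oxo-2-(prop-2-en-1-yloxy)ethyl]octahydro-1-benzofuran-7-yl (2Z)-2-methylbut-2-enoate
Conditions: angelic acid, 2,4,6-Cl3C6H2COCl, Et3N, toluene, rt; then 23, DMAP, 60 °C
Reagents that add atoms: angelic acid [(2Z)-2-methylbut-2-enoic acid], C/C=C(/C)C(=O)O
Why: Yamaguchi esterification with the preformed mixed anhydride acylates the hindered C9 hydroxyl under conditions that should keep the Z geometry of the angelate.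

Step 18
Reactants: 24 4-(acetyloxy)-3-[(dimethylamino)methyl]-6-ethenyl-6-methyl-2-oxo-5-[2-oxo-2-(prop-2-en-1-yloxy)ethyl]octahydro-1-benzofuran-7-yl (2Z)-2-methylbut-2-enoate
Product: 25 {4-(acetyloxy)-3-[(dimethylamino)methyl]-6-ethenyl-6-methyl-7-{[(2Z)-2-methylbut-2-enoyl]oxy}-2-oxooctahydro-1-benzofuran-5-yl}acetic acid
Conditions: Pd(PPh3)4 (5 mol %), morpholine, THF, rt
Reagents that add atoms: none
Why: palladium-catalysed deallylation (π-allyl formation and capture by morpholine) frees the C15 acid without touching the other esters.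

Step 19
Reactants: 25 {4-(acetyloxy)-3-[(dimethylamino)methyl]-6-ethenyl-6-methyl-7-{[(2Z)-2-methylbut-2-enoyl]oxy}-2-oxooctahydro-1-benzofuran-5-yl}acetic acid
Product: 27 4-(acetyloxy)-3-[(dimethylamino)methyl]-6-ethenyl-5-(2-hydroxyethyl)-6-methyl-2-oxooctahydro-1-benzofuran-7-yl (2Z)-2-methylbut-2-enoate, via mixed carbonic anhydride 26 (not isolated)
Conditions: iBuOCOCl, N-methylmorpholine, THF, −15 °C; then NaBH4, H2O, 0 °C
Reagents that add atoms: none
Why: activation of the acid as its mixed carbonic anhydride and chemoselective borohydride reduction give the primary alcohol; lactone, acetate and angelate are not reduced under these conditions.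

Step 20
Reactants: 27 4-(acetyloxy)-3-[(dimethylamino)methyl]-6-ethenyl-5-(2-hydroxyethyl)-6-methyl-2-oxooctahydro-1-benzofuran-7-yl (2Z)-2-methylbut-2-enoate
Product: 28 4-(acetyloxy)-3-[(dimethylamino)methyl]-6-ethenyl-6-methyl-2-oxo-5-(2-oxoethyl)octahydro-1-benzofuran-7-yl (2Z)-2-methylbut-2-enoate
Conditions: Dess–Martin periodinane, CH2Cl2, 0 °C to rt
Reagents that add atoms: none
Why: Dess–Martin oxidation of the primary alcohol to the aldehyde under mild, non-epimerising conditions.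

Step 21
Reactants: 28 4-(acetyloxy)-3-[(dimethylamino)methyl]-6-ethenyl-6-methyl-2-oxo-5-(2-oxoethyl)octahydro-1-benzofuran-7-yl (2Z)-2-methylbut-2-enoate
Product: 30 4-(acetyloxy)-3-[(dimethylamino)methyl]-6-ethenyl-6-methyl-2-oxo-5-(3-oxoprop-1-en-2-yl)octahydro-1-benzofuran-7-yl (2Z)-2-methylbut-2-enoate, via Mannich base 29 (not isolated)
Conditions: CH2=NMe2+ I−, Et3N, CH2Cl2, rt
Reagents that add atoms: N,N-dimethylmethyleneiminium iodide (Eschenmoser's salt), C=[N+](C)C.[I-]
Why: Mannich reaction of the aldehyde at C4 followed by elimination of dimethylamine gives the 2-substituted acrolein (α-methylenation).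

Step 22
Reactants: 30 4-(acetyloxy)-3-[(dimethylamino)methyl]-6-ethenyl-6-methyl-2-oxo-5-(3-oxoprop-1-en-2-yl)octahydro-1-benzofuran-7-yl (2Z)-2-methylbut-2-enoate
Product: 32 (3aR,4S,5R,6S,7S,7aR)-4-(acetyloxy)-6-ethenyl-6-methyl-3-methylidene-2-oxo-5-(3-oxoprop-1-en-2-yl)octahydro-1-benzofuran-7-yl (2Z)-2-methylbut-2-enoate, via trimethylammonium iodide 31 (not isolated)
Conditions: MeI, MeCN, rt; then aq. NaHCO3, EtOAc, rt
Reagents that add atoms: none
Why: N-methylation and Hofmann-type elimination of trimethylamine from the β-ammonio lactone unveil the α-methylene lactone and give the target.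

## Compound list

1 | cyclopentane-1,3-dione | O=C1CCC(=O)C1 | starting material
2 | 3-[(tert-butyldimethylsilyl)oxy]cyclopent-2-en-1-one | O=C1CCC(O[Si](C)(C)C(C)(C)C)=C1 | intermediate
3 | (±)-3-[(tert-butyldimethylsilyl)oxy]-5-methylcyclopent-2-en-1-one | CC1CC(O[Si](C)(C)C(C)(C)C)=CC1=O | intermediate
4 | 1,1-dimethoxypropan-2-one | CC(=O)C(OC)OC | starting material
5 | (S)-1-phenylethanol | C[C@H](O)c1ccccc1 | starting material
6 | 1-methoxy-1-[(1S)-1-phenylethoxy]propan-2-one (both acetal epimers) | CC(=O)C(OC)O[C@@H](C)c1ccccc1 | intermediate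
7 | triethyl({3-methoxy-3-[(1S)-1-phenylethoxy]prop-1-en-2-yl}oxy)silane (both acetal epimers) | C=C(O[Si](CC)(CC)CC)C(OC)O[C@@H](C)c1ccccc1 | intermediate
8 | 1,3-bis[(tert-butyldimethylsilyl)oxy]-4-methylcyclopenta-1,3-diene (not isolated) | CC1=C(O[Si](C)(C)C(C)(C)C)C=C(O[Si](C)(C)C(C)(C)C)C1 | intermediate
9 | 1,6-bis[(tert-butyldimethylsilyl)oxy]-5-methyl-4-[(1S)-1-phenylethoxy]bicyclo[3.2.1]oct-6-en-3-one; 4-alkoxy group equatorial, on the side of the C6=C7 bridge; configuration as in the SMILES | C3=C(O[Si](C)(C)C(C)(C)C)[C@]1(C)[C@H](O[C@@H](C)c2ccccc2)C(=O)C[C@@]3(O[Si](C)(C)C(C)(C)C)C1 | intermediate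
10 | tert-butyl {1,6-bis[(tert-butyldimethylsilyl)oxy]-5-methyl-3-oxo-4-[(1S)-1-phenylethoxy]bicyclo[3.2.1]oct-6-en-2-yl}acetate, side chain axial, trans to the 4-alkoxy group (not isolated) | C3=C(O[Si](C)(C)C(C)(C)C)[C@]1(C)[C@H](O[C@@H](C)c2ccccc2)C(=O)[C@@H](CC(=O)OC(C)(C)C)[C@@]3(O[Si](C)(C)C(C)(C)C)C1 | intermediate
11 | tert-butyl {1,6-bis[(tert-butyldimethylsilyl)oxy]-5-methyl-3-oxo-4-[(1S)-1-phenylethoxy]bicyclo[3.2.1]oct-6-en-2-yl}acetate, side chain equatorial, cis to the 4-alkoxy group | C3=C(O[Si](C)(C)C(C)(C)C)[C@]1(C)[C@H](O[C@@H](C)c2ccccc2)C(=O)[C@H](CC(=O)OC(C)(C)C)[C@@]3(O[Si](C)(C)C(C)(C)C)C1 | intermediate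
12 | tert-butyl {1,6-bis[(tert-butyldimethylsilyl)oxy]-3-hydroxy-5-methyl-4-[(1S)-1-phenylethoxy]bicyclo[3.2.1]oct-6-en-2-yl}acetate; 3-OH axial, substituents at C2, C3 and C4 all cis | C3=C(O[Si](C)(C)C(C)(C)C)[C@]1(C)[C@H](O[C@@H](C)c2ccccc2)[C@H](O)[C@H](CC(=O)OC(C)(C)C)[C@@]3(O[Si](C)(C)C(C)(C)C)C1 | intermediate
13 | tert-butyl 2-{1,6-bis[(tert-butyldimethylsilyl)oxy]-3-hydroxy-5-methyl-4-[(1S)-1-phenylethoxy]bicyclo[3.2.1]oct-6-en-2-yl}-3-(dimethylamino)propanoate (both epimers at the aminomethyl-bearing carbon) | C3=C(O[Si](C)(C)C(C)(C)C)[C@]1(C)[C@H](O[C@@H](C)c2ccccc2)[C@H](O)[C@H](C(CN(C)C)C(=O)OC(C)(C)C)[C@@]3(O[Si](C)(C)C(C)(C)C)C1 | intermediate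
14 | tert-butyl 3-(dimethylamino)-2-{1,3-dihydroxy-5-methyl-6-oxo-4-[(1S)-1-phenylethoxy]bicyclo[3.2.1]octan-2-yl}propanoate | C3C(=O)[C@]1(C)[C@H](O[C@@H](C)c2ccccc2)[C@H](O)[C@H](C(CN(C)C)C(=O)OC(C)(C)C)[C@@]3(O)C1 | intermediate
15 | tert-butyl 3-(dimethylamino)-2-{1-hydroxy-5-methyl-6-oxo-4-[(1S)-1-phenylethoxy]-3-[(triethylsilyl)oxy]bicyclo[3.2.1]octan-2-yl}propanoate | C3C(=O)[C@]1(C)[C@H](O[C@@H](C)c2ccccc2)[C@H](O[Si](CC)(CC)CC)[C@H](C(CN(C)C)C(=O)OC(C)(C)C)[C@@]3(O)C1 | intermediate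
16 | potassium enolate of the ring-opened methyl ketone: the cyclohexanone of 17 carrying C(O−)=CH2 in place of the enol triflate (not isolated) | C=C([O-])[C@]1(C)[C@H](O[C@@H](C)c2ccccc2)[C@H](O[Si](CC)(CC)CC)[C@H](C(CN(C)C)C(=O)OC(C)(C)C)C(=O)C1.[K+] | intermediate
17 | tert-butyl 3-(dimethylamino)-2-{4-methyl-6-oxo-3-[(1S)-1-phenylethoxy]-2-[(triethylsilyl)oxy]-4-[1-(trifluoromethanesulfonyloxy)ethenyl]cyclohexyl}propanoate; ring substituents at C1, C2, C3 and the enol triflate all on one face | C=C(OS(=O)(=O)C(F)(F)F)[C@]1(C)[C@H](O[C@@H](C)c2ccccc2)[C@H](O[Si](CC)(CC)CC)[C@H](C(CN(C)C)C(=O)OC(C)(C)C)C(=O)C1 | intermediate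
18 | tert-butyl 3-(dimethylamino)-2-{4-ethenyl-4-methyl-6-oxo-3-[(1S)-1-phenylethoxy]-2-[(triethylsilyl)oxy]cyclohexyl}propanoate | C=C[C@]1(C)[C@H](O[C@@H](C)c2ccccc2)[C@H](O[Si](CC)(CC)CC)[C@H](C(CN(C)C)C(=O)OC(C)(C)C)C(=O)C1 | intermediate
19 | tert-butyl 3-(dimethylamino)-2-{4-ethenyl-4-methyl-6-oxo-5-[2-oxo-2-(prop-2-en-1-yloxy)ethyl]-3-[(1S)-1-phenylethoxy]-2-[(triethylsilyl)oxy]cyclohexyl}propanoate; C5 side chain cis to the ring methyl | C=C[C@]1(C)[C@H](O[C@@H](C)c2ccccc2)[C@H](O[Si](CC)(CC)CC)[C@H](C(CN(C)C)C(=O)OC(C)(C)C)C(=O)[C@H]1CC(=O)OCC=C | intermediate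
20 | tert-butyl 3-(dimethylamino)-2-{4-ethenyl-2-hydroxy-4-methyl-6-oxo-5-[2-oxo-2-(prop-2-en-1-yloxy)ethyl]-3-[(1S)-1-phenylethoxy]cyclohexyl}propanoate (not isolated) | C=C[C@]1(C)[C@H](O[C@@H](C)c2ccccc2)[C@H](O)[C@H](C(CN(C)C)C(=O)OC(C)(C)C)C(=O)[C@H]1CC(=O)OCC=C | intermediate
21 | tert-butyl 3-(dimethylamino)-2-{4-ethenyl-2,6-dihydroxy-4-methyl-5-[2-oxo-2-(prop-2-en-1-yloxy)ethyl]-3-[(1S)-1-phenylethoxy]cyclohexyl}propanoate; the two hydroxyls trans (1,3-anti) | C=C[C@]1(C)[C@H](O[C@@H](C)c2ccccc2)[C@H](O)[C@H](C(CN(C)C)C(=O)OC(C)(C)C)[C@@H](O)[C@H]1CC(=O)OCC=C | intermediate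
22 | tert-butyl 2-{6-(acetyloxy)-4-ethenyl-2-hydroxy-4-methyl-5-[2-oxo-2-(prop-2-en-1-yloxy)ethyl]-3-[(1S)-1-phenylethoxy]cyclohexyl}-3-(dimethylamino)propanoate | C=C[C@]1(C)[C@H](O[C@@H](C)c2ccccc2)[C@H](O)[C@H](C(CN(C)C)C(=O)OC(C)(C)C)[C@@H](OC(C)=O)[C@H]1CC(=O)OCC=C | intermediate
23 | prop-2-en-1-yl {4-(acetyloxy)-3-[(dimethylamino)methyl]-6-ethenyl-7-hydroxy-6-methyl-2-oxooctahydro-1-benzofuran-5-yl}acetate (cis-fused lactone; ring configuration as in the target) | C=C[C@]1(C)[C@H](O)[C@@H]2OC(=O)C(CN(C)C)[C@@H]2[C@@H](OC(C)=O)[C@H]1CC(=O)OCC=C | intermediate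
24 | 4-(acetyloxy)-3-[(dimethylamino)methyl]-6-ethenyl-6-methyl-2-oxo-5-[2-oxo-2-(prop-2-en-1-yloxy)ethyl]octahydro-1-benzofuran-7-yl (2Z)-2-methylbut-2-enoate | C=C[C@]1(C)[C@H](OC(=O)/C(C)=C\C)[C@@H]2OC(=O)C(CN(C)C)[C@@H]2[C@@H](OC(C)=O)[C@H]1CC(=O)OCC=C | intermediate
25 | {4-(acetyloxy)-3-[(dimethylamino)methyl]-6-ethenyl-6-methyl-7-{[(2Z)-2-methylbut-2-enoyl]oxy}-2-oxooctahydro-1-benzofuran-5-yl}acetic acid | C=C[C@]1(C)[C@H](OC(=O)/C(C)=C\C)[C@@H]2OC(=O)C(CN(C)C)[C@@H]2[C@@H](OC(C)=O)[C@H]1CC(=O)O | intermediate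
26 | mixed anhydride of 25 with 2-methylpropyl hydrogen carbonate (not isolated) | C=C[C@]1(C)[C@H](OC(=O)/C(C)=C\C)[C@@H]2OC(=O)C(CN(C)C)[C@@H]2[C@@H](OC(C)=O)[C@H]1CC(=O)OC(=O)OCC(C)C | intermediate
27 | 4-(acetyloxy)-3-[(dimethylamino)methyl]-6-ethenyl-5-(2-hydroxyethyl)-6-methyl-2-oxooctahydro-1-benzofuran-7-yl (2Z)-2-methylbut-2-enoate | C=C[C@]1(C)[C@H](OC(=O)/C(C)=C\C)[C@@H]2OC(=O)C(CN(C)C)[C@@H]2[C@@H](OC(C)=O)[C@H]1CCO | intermediate
28 | 4-(acetyloxy)-3-[(dimethylamino)methyl]-6-ethenyl-6-methyl-2-oxo-5-(2-oxoethyl)octahydro-1-benzofuran-7-yl (2Z)-2-methylbut-2-enoate | C=C[C@]1(C)[C@H](OC(=O)/C(C)=C\C)[C@@H]2OC(=O)C(CN(C)C)[C@@H]2[C@@H](OC(C)=O)[C@H]1CC=O | intermediate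
29 | 4-(acetyloxy)-5-[1-(dimethylamino)-3-oxopropan-2-yl]-3-[(dimethylamino)methyl]-6-ethenyl-6-methyl-2-oxooctahydro-1-benzofuran-7-yl (2Z)-2-methylbut-2-enoate (not isolated) | C=C[C@]1(C)[C@H](OC(=O)/C(C)=C\C)[C@@H]2OC(=O)C(CN(C)C)[C@@H]2[C@@H](OC(C)=O)[C@H]1C(CN(C)C)C=O | intermediate
30 | 4-(acetyloxy)-3-[(dimethylamino)methyl]-6-ethenyl-6-methyl-2-oxo-5-(3-oxoprop-1-en-2-yl)octahydro-1-benzofuran-7-yl (2Z)-2-methylbut-2-enoate | C=C[C@]1(C)[C@H](OC(=O)/C(C)=C\C)[C@@H]2OC(=O)C(CN(C)C)[C@@H]2[C@@H](OC(C)=O)[C@H]1C(=C)C=O | intermediate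
31 | N,N,N-trimethylammonium iodide of 30 (not isolated) | C=C[C@]1(C)[C@H](OC(=O)/C(C)=C\C)[C@@H]2OC(=O)C(C[N+](C)(C)C)[C@@H]2[C@@H](OC(C)=O)[C@H]1C(=C)C=O.[I-] | intermediate
32 | (3aR,4S,5R,6S,7S,7aR)-4-(acetyloxy)-6-ethenyl-6-methyl-3-methylidene-2-oxo-5-(3-oxoprop-1-en-2-yl)octahydro-1-benzofuran-7-yl (2Z)-2-methylbut-2-enoate | C=C[C@]1(C)[C@H](OC(=O)/C(C)=C\C)[C@@H]2OC(=O)C(=C)[C@@H]2[C@@H](OC(C)=O)[C@H]1C(=C)C=O | target

## Step count and risks

Total: 22 steps. Longest linear sequence: 20 steps (steps 1, 2 and 5 to 22); steps 3 and 4 make the second component of the key step.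

The three steps most likely to fail:

Step 5 (key step). What may go wrong: loss of regiocontrol in the first carbon–carbon bond formation, capture of the intermediate cation before the ring closes (open-chain Mukaiyama adduct or (3+2) closure), or weak facial induction by the auxiliary. The fallback sets out from diene 8 (made from 3 as in step 5) and acetal 6 and comes back at 9; it makes the two bonds one after the other. A BF3·OEt2-promoted vinylogous Mukaiyama addition of 8 to the oxocarbenium ion from 6 forms only the C9–C10 bond and gives, after loss of one silyl group, the open-chain methyl ketone 3-[(tert-butyldimethylsilyl)oxy]-5-methyl-5-{2-oxo-1-[(1S)-1-phenylethoxy]propyl}cyclopent-2-en-1-one F1, whose diastereomers can be separated. Kinetic enolisation of the methyl ketone with LiN(iPr)2 and TBSOTf gives the silyl enol ether 3-[(tert-butyldimethylsilyl)oxy]-5-{2-[(tert-butyldimethylsilyl)oxy]-1-[(1S)-1-phenylethoxy]prop-2-en-1-yl}-5-methylcyclopent-2-en-1-one F2. A catalytic amount of Me3SiOTf then closes the C6–C7 bond by an intramolecular Mukaiyama–Michael addition, with transfer of the silyl group to the ring carbonyl oxygen, to give 9.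

Step 13. What may go wrong: enolisation toward C7 with β-elimination of the C8 silyloxy group, proton transfer from the bromoacetate instead of alkylation, or attack on the α face. The fallback sets out from 18 and comes back at 19; it uses a metalated hydrazone in place of the ketone enolate. Condensation of 18 with Me2NNH2 gives the N,N-dimethylhydrazone of 18 F3; LiN(iPr)2 deprotonates it at the less substituted α-carbon C5, and the more nucleophilic azaenolate is alkylated with prop-2-en-1-yl bromoacetate from the β face to give the C5-alkylated N,N-dimethylhydrazone F4; hydrolysis with CuCl2 in buffered aqueous THF gives 19.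

Step 17. What may go wrong: slow acylation of the neopentyl-type C9 hydroxyl, with isomerisation of the activated angelic acid to the tiglate during the long reaction time. The fallback sets out from 23 and comes back at 24; it builds the Z double bond on the molecule instead of transferring it. Esterification of 23 with 2-[bis(2,2,2-trifluoroethoxy)phosphoryl]propanoic acid (DCC, DMAP) gives the C9 2-[bis(2,2,2-trifluoroethoxy)phosphoryl]propanoate F5. A Still–Gennari olefination with acetaldehyde (KN(SiMe3)2, 18-crown-6, THF, −78 °C) then gives the (2Z)-2-methylbut-2-enoate 24.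

Further compounds
F1 | step 5 | 3-[(tert-butyldimethylsilyl)oxy]-5-methyl-5-{2-oxo-1-[(1S)-1-phenylethoxy]propyl}cyclopent-2-en-1-one | CC(=O)[C@@H](O[C@@H](C)c1ccccc1)[C@]2(C)CC(O[Si](C)(C)C(C)(C)C)=CC2=O
F2 | step 5 | 3-[(tert-butyldimethylsilyl)oxy]-5-{2-[(tert-butyldimethylsilyl)oxy]-1-[(1S)-1-phenylethoxy]prop-2-en-1-yl}-5-methylcyclopent-2-en-1-one | C=C(O[Si](C)(C)C(C)(C)C)[C@@H](O[C@@H](C)c1ccccc1)[C@]2(C)CC(O[Si](C)(C)C(C)(C)C)=CC2=O
F3 | step 13 | tert-butyl 3-(dimethylamino)-2-{6-(2,2-dimethylhydrazinylidene)-4-ethenyl-4-methyl-3-[(1S)-1-phenylethoxy]-2-[(triethylsilyl)oxy]cyclohexyl}propanoate | C=C[C@]1(C)[C@H](O[C@@H](C)c2ccccc2)[C@H](O[Si](CC)(CC)CC)[C@H](C(CN(C)C)C(=O)OC(C)(C)C)C(=NN(C)C)C1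
F4 | step 13 | tert-butyl 3-(dimethylamino)-2-{6-(2,2-dimethylhydrazinylidene)-4-ethenyl-4-methyl-5-[2-oxo-2-(prop-2-en-1-yloxy)ethyl]-3-[(1S)-1-phenylethoxy]-2-[(triethylsilyl)oxy]cyclohexyl}propanoate | C=C[C@]1(C)[C@H](O[C@@H](C)c2ccccc2)[C@H](O[Si](CC)(CC)CC)[C@H](C(CN(C)C)C(=O)OC(C)(C)C)C(=NN(C)C)[C@H]1CC(=O)OCC=C
F5 | step 17 | 4-(acetyloxy)-3-[(dimethylamino)methyl]-6-ethenyl-6-methyl-2-oxo-5-[2-oxo-2-(prop-2-en-1-yloxy)ethyl]octahydro-1-benzofuran-7-yl 2-[bis(2,2,2-trifluoroethoxy)phosphoryl]propanoate | C=C[C@]1(C)[C@H](OC(=O)C(C)P(=O)(OCC(F)(F)F)OCC(F)(F)F)[C@@H]2OC(=O)C(CN(C)C)[C@@H]2[C@@H](OC(C)=O)[C@H]1CC(=O)OCC=C
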